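The earlier runs and the new flask are simulated for substances that don't exist, and the scatter is random.

In the ochre run the fastest rung of the ladder is over before the first reading: by 0.417 min the electrophile stands at 59%. On the next rung it creeps to 50% by 2.50 min. On the slowest rung no change can be seen: at 4.00 min ochre still reads 50%, with a scatter of 2 percentage points. Amber, charged with more nucleophile, ends at 0% electrophile, so I take ochre to stop for want of nucleophile, its limiting reagent, and not for want of time.

all flasks: electrophile 0.0010 M

| flask | nucleophile | protic impurity | remark | time |
|---|---|---|---|---|
| ochre | 1.1 mM | 1 mM | run made earlier |  |
| amber | 2.7 mM | 1 mM | run made earlier |  |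
| east | 2.00 mM | 1.00 mM |  | 5.0 min |
| north | 1.00 mM | 1.00 mM |  | 5.0 min |

- ochre (time / min: electrophile / %, target / %): 0.417: 59, 0; 1.33: 53, 0; 2.50: 50, 0; 4.00: 50, 0
- amber (time / min: electrophile / %, target / %): 0.417: 1, 30; 1.33: 2, 24; 2.50: 1, 20; 4.00: 0, 24

(scatter of a reading: 2 percentage points)



- part of the electrophile that has reacted at the end, east
- part of the electrophile that has reacted at the end, north
- what raising the concentration of nucleophile from its lowest to its highest value here does to the part of the electrophile that has reacted (changes below 5 percentage points count as none) (no change / it falls / it rises)

The asked time 5.0 min lies beyond the last reading, so I expect both new flasks to be at rest by then. I therefore divide the rate at which nucleophile is used by the rate at which electrophile is used, and time drops out. If ochre spent its whole 1.1 mM of nucleophile on the 50.0% of its electrophile that reacted, then ν = 2.20, the cost in nucleophile per electrophile consumed. This is a reading and carries the scatter. Amber's charge pays for 1.23 times its electrophile, which fits its final reading.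

The protic impurity is charged alike in the new flasks, so I hold ν fixed. My reckoning gives 90.9% reacted for east and 45.5% for north, a rise.

The forecast, slightly above mine on both, says 93% for east and 46% for north, with the answer it rises, on the ground that “1.1 mM of nucleophile removes only about 0.5 mM of electrophile”.

The flasks give 99.9% for east and 43.8% for north: it rises, by 56 points.

    electrophile + nucleophile → acid set free + target (k = 93.0 M⁻¹ s⁻¹)
    nucleophile + acid set free ⇌ protonated nucleophile, settled at all times (K = 83000 M⁻¹)
    nucleophile + protic impurity → quenched reagent (k = 510 M⁻¹ s⁻¹)
    electrophile + target → side product (k = 250 M⁻¹ s⁻¹)

North has come to rest at a cost of 2.28, close to ν, with 0.027% of its nucleophile left. Ten times the time adds 0.33 points. A neighbour, like north but with 0.0017 M of protic impurity, reaches 24.2%, a cost of 4.13, above ν. East spent 1.95 per electrophile, bound nucleophile counted, which is below ν. East has 0.14% of its electrophile left, and ten times the time takes its conversion from 99.9% to 100%.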